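**Strategy.** Ring A is disconnected across C1–C6 and C3–C4 (benzoate numbering). Its C1, C2 and C3 – the carboxyl-, ether-oxygen- and formyl-bearing carbons – form a (Z)-3-aryloxycrotonate that is already locked inside ring B as a seven-membered enol-ether lactone on ring C; the key step exploits exactly this unit. In one operation the lactone's vinylogous methyl is acylated by a 3-methoxybutenoyl unit and the lactone α-carbon closes onto the methoxy-bearing carbon, so the arene, the diaryl ether and the depsidone lactone appear together. The precursor is 8-methoxy-4,6-dimethyl-2H-benzo[b][1,4]dioxepin-2-one. A temporary bromine at ring A C5 then steers ring D annulation to ring C and formylation to C3.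

Key step: step 11

Remark: ring A carbons carry benzoate numbers (C1 carboxyl, C2 ether oxygen, C3, C4 hydroxyl, C5, C6 methyl); compound names use 11H-dibenzo[b,e][1,4]dioxepin-11-one numbering, where ring A C5 is C2 and ring A C3 is C4, and ring C holds C6 (methyl), C7, C8 (oxygen) and C9.

Step 1
Reactants: 1 2,4-dihydroxy-6-methylbenzaldehyde
Product: 2 2-hydroxy-4-methoxy-6-methylbenzaldehyde
Conditions: MeI (1.05 equiv), K2CO3, acetone, rt
Reagents that add atoms: iodomethane, CI
Why: Williamson O-methylation should be selective for the 4-hydroxyl because the 2-hydroxyl is tied up in a hydrogen bond to the aldehyde and is the weaker nucleophile.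

Step 2
Reactants: 2 2-hydroxy-4-methoxy-6-methylbenzaldehyde
Product: 3 2-(allyloxy)-4-methoxy-6-methylbenzaldehyde
Conditions: allyl bromide, K2CO3, DMF, 60 °C
Reagents that add atoms: allyl bromide, C=CCBr
Why: Williamson etherification under more forcing conditions caps the chelated phenol with an allyl group, which cannot migrate between neighbouring catechol oxygens and is later removed under neutral conditions.

Step 3
Reactants: 3 2-(allyloxy)-4-methoxy-6-methylbenzaldehyde
Product: 5 2-(allyloxy)-4-methoxy-6-methylphenol, via aryl formate 4 (not isolated)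
Conditions: mCPBA, CH2Cl2, 0 °C to rt; then K2CO3 (cat.), MeOH, rt
Reagents that add atoms: 3-chloroperoxybenzoic acid, OOC(=O)c1cccc(Cl)c1
Why: Dakin-type Baeyer–Villiger oxidation of the electron-rich aldehyde should proceed by aryl migration to the formate, which mild methanolysis cleaves to the phenol flanked by the methyl and allyloxy groups.

Step 4
Reactants: 6 ethyl but-2-ynoate
Product: 7 ethyl (Z)-3-iodobut-2-enoate
Conditions: NaI, AcOH, 115 °C
Reagents that add atoms: sodium iodide, [Na+].[I-]
Why: Hydroiodination of the ynoate by conjugate addition of iodide and anti protonation should give the (Z)-β-iodo enoate stereoselectively.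

Step 5
Reactants: 5 2-(allyloxy)-4-methoxy-6-methylphenol and 7 ethyl (Z)-3-iodobut-2-enoate
Product: 8 ethyl (Z)-3-[2-(allyloxy)-4-methoxy-6-methylphenoxy]but-2-enoate
Conditions: CuI (10 mol %), N,N-dimethylglycine (30 mol %), Cs2CO3, 1,4-dioxane, 60 °C
Reagents that add atoms: none
Why: Copper-catalysed Ullmann-type C–O coupling of the hindered phenol with the vinyl iodide should proceed with retention of alkene geometry, which places the aryloxy group cis to the ester as ring B requires.

Step 6
Reactants: 8 ethyl (Z)-3-[2-(allyloxy)-4-methoxy-6-methylphenoxy]but-2-enoate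
Product: 9 (Z)-3-[2-(allyloxy)-4-methoxy-6-methylphenoxy]but-2-enoic acid
Conditions: LiOH, THF/H2O, rt; then 1 M HCl, 0 °C
Reagents that add atoms: lithium hydroxide, [Li+].[OH-]
Why: Ester saponification should leave the enol ether and its geometry untouched because the vinylogous carbonate is a poor acceptor for hydroxide.

Step 7
Reactants: 9 (Z)-3-[2-(allyloxy)-4-methoxy-6-methylphenoxy]but-2-enoic acid
Product: 10 (Z)-3-(2-hydroxy-4-methoxy-6-methylphenoxy)but-2-enoic acid
Conditions: Pd(PPh3)4 (5 mol %), morpholine, THF, rt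
Reagents that add atoms: none
Why: Tsuji–Trost-type deallylation, in which zerovalent palladium ionises the aryl allyl ether and morpholine captures the allyl fragment, unveils the phenol under neutral conditions while the enoate sits as an unreactive carboxylate.

Step 8
Reactants: 10 (Z)-3-(2-hydroxy-4-methoxy-6-methylphenoxy)but-2-enoic acid
Product: 11 8-methoxy-4,6-dimethyl-2H-benzo[b][1,4]dioxepin-2-one
Conditions: DCC, CH2Cl2 (0.01 M), 0 °C to rt
Reagents that add atoms: none
Why: Carbodiimide lactonisation of an ortho-hydroxyaryl ether acid, the ring closure commonly used for depsidones, should be favoured because the (Z)-alkene and the arene hold the phenol next to the activated carboxyl.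

Step 9
Reactants: 12 methyl (E)-3-methoxybut-2-enoate
Product: 13 (E)-3-methoxybut-2-enoic acid
Conditions: KOH, MeOH/H2O, 60 °C; then HCl to pH 3, 0 °C
Reagents that add atoms: potassium hydroxide, [K+].[OH-]
Why: Saponification followed by cold, mild acidification should give the acid without hydrolysing the enol ether.

Step 10
Reactants: 13 (E)-3-methoxybut-2-enoic acid
Product: 14 (E)-3-methoxybut-2-enoyl chloride
Conditions: (COCl)2, DMF (cat.), CH2Cl2, 0 °C to rt
Reagents that add atoms: oxalyl chloride, O=C(Cl)C(=O)Cl
Why: Acid chloride formation through the catalytic chloroiminium species is mild enough for the enol ether, and the crude chloride is used directly.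

Step 11
Reactants: 11 8-methoxy-4,6-dimethyl-2H-benzo[b][1,4]dioxepin-2-one and 14 (E)-3-methoxybut-2-enoyl chloride
Product: 16 3-hydroxy-8-methoxy-1,6-dimethyl-11H-dibenzo[b,e][1,4]dioxepin-11-one, via acylated lactone 15 (not isolated)
Conditions: LiN(SiMe3)2 (2.2 equiv), THF, −78 °C; 14 (1.0 equiv), −78 °C to 0 °C; then aq. HCl
Reagents that add atoms: none
Why: Proposed new method: LiN(SiMe3)2 removes a proton from the C4 methyl of 11, which is vinylogous to the lactone carbonyl, and the resulting extended enolate is acylated by 14 at that terminal carbon to give 15, whose doubly activated CH2 is deprotonated at once by the second equivalent of base. On warming, the lactone α-carbon of this anion adds to the methoxy-bearing β-carbon of the enone, methoxide is expelled and the cyclohexadienone enolises to the phenoxide of 16, so that ring A C3–C4 and C1–C6 are formed in one flask. The closest known chemistry is the [3+3] resorcylate synthesis from 1,3-dioxygenated dienolates (dioxinone or bis-silyl dienol ether type) and β-oxygenated acyl electrophiles, together with the terminal acylation of 3-alkoxycrotonate dienolates. Ring A closes in a 6-endo-trig addition–elimination (equally a 6π closure of the trienolate), and no stereocentre is created. The step needs acylation at the terminal carbon instead of the α-carbon or oxygen, which the β-aryloxy substituent should secure by making the dienolate a vinylogous ester enolate that reacts at its methyl terminus, as dioxinone dienolates do. It also needs the aryl lactone to survive, which the non-nucleophilic amide base at −78 °C should secure, while the cis geometry enforced by ring B keeps the new ketone away from the lactone carbonyl and so blocks pyrone formation.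

Step 12
Reactants: 16 3-hydroxy-8-methoxy-1,6-dimethyl-11H-dibenzo[b,e][1,4]dioxepin-11-one
Product: 17 2-bromo-3-hydroxy-8-methoxy-1,6-dimethyl-11H-dibenzo[b,e][1,4]dioxepin-11-one
Conditions: NBS (1.0 equiv), CH2Cl2, −20 °C to 0 °C
Reagents that add atoms: N-bromosuccinimide, O=C1CCC(=O)N1Br
Why: Electrophilic aromatic bromination of the free phenol ring should go ortho to the hydroxyl at the carbon para to the diaryl ether oxygen (ring A C5) and not between the two oxygens, which puts a removable block on the site that would otherwise capture the later electrophiles.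

Step 13
Reactants: 17 2-bromo-3-hydroxy-8-methoxy-1,6-dimethyl-11H-dibenzo[b,e][1,4]dioxepin-11-one
Product: 18 2-bromo-3,8-dihydroxy-1,6-dimethyl-11H-dibenzo[b,e][1,4]dioxepin-11-one
Conditions: BBr3, CH2Cl2, −78 °C to 0 °C; then H2O
Reagents that add atoms: none
Why: Lewis-acid demethylation of the aryl methyl ether (bromide attack on the O-methyl of the boron-bound ether) is standard for depsidone methyl ethers and should spare the hindered lactone.

Step 14
Reactants: 18 2-bromo-3,8-dihydroxy-1,6-dimethyl-11H-dibenzo[b,e][1,4]dioxepin-11-one and 19 3-methylbut-2-enoic acid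
Product: 21 2-bromo-4-deformyl-mollicellin A (2,2-dimethyl-2,3-dihydro-4H-pyran-4-one ring D fused to ring C: carbonyl carbon on C7 / ring oxygen on C8), via ortho-acylphenol 20 (not isolated)
Conditions: P2O5/MeSO3H (1:10 w/w), 19 (1.2 equiv), 60 °C
Reagents that add atoms: none
Why: Friedel–Crafts acylation by the mixed anhydride of 19 should occur ortho to the ring C hydroxyl at C7 (para to the lactone oxygen and not between two oxygens), and oxa-Michael closure of the resulting enone 20 then gives the 2,2-dimethylchromanone, ring A being protected by its ester and by the bromine on its most nucleophilic carbon.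

Step 15
Reactants: 21 2-bromo-4-deformyl-mollicellin A
Product: 23 2-bromo-mollicellin A, via chloromethoxymethyl arene 22 (not isolated)
Conditions: Cl2CHOMe, TiCl4, CH2Cl2, −10 °C to rt; then ice/1 M HCl
Reagents that add atoms: dichloromethyl methyl ether, COC(Cl)Cl; water, O
Why: In this Rieche formylation the titanium phenoxide of ring A directs the electrophile ortho to the hydroxyl, and with C5 brominated the only open ortho carbon is C3 between the two oxygens.

Step 16
Reactants: 23 2-bromo-mollicellin A
Product: 24 Mollicellin A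
Conditions: Pd(OAc)2 (5 mol %), PPh3 (20 mol %), HCO2H, Et3N, DMF, 80 °C
Reagents that add atoms: none
Why: Palladium-catalysed transfer hydrogenolysis of the aryl bromide with formate as hydride source should remove the blocking group without reducing the aldehyde, the ketone or the lactone.

**Compound list**

1 | 2,4-dihydroxy-6-methylbenzaldehyde | Cc1cc(O)cc(O)c1C=O | starting material
2 | 2-hydroxy-4-methoxy-6-methylbenzaldehyde | Cc1cc(OC)cc(O)c1C=O | intermediate
3 | 2-(allyloxy)-4-methoxy-6-methylbenzaldehyde | Cc1cc(OC)cc(OCC=C)c1C=O | intermediate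
4 | 2-(allyloxy)-4-methoxy-6-methylphenyl formate (not isolated) | Cc1cc(OC)cc(OCC=C)c1OC=O | intermediate
5 | 2-(allyloxy)-4-methoxy-6-methylphenol | Cc1cc(OC)cc(OCC=C)c1O | intermediate
6 | ethyl but-2-ynoate | CCOC(=O)C#CC | starting material
7 | ethyl (Z)-3-iodobut-2-enoate | C/C(I)=C/C(=O)OCC | intermediate
8 | ethyl (Z)-3-[2-(allyloxy)-4-methoxy-6-methylphenoxy]but-2-enoate | C/C(Oc1c(C)cc(OC)cc1OCC=C)=C/C(=O)OCC | intermediate
9 | (Z)-3-[2-(allyloxy)-4-methoxy-6-methylphenoxy]but-2-enoic acid | C/C(Oc1c(C)cc(OC)cc1OCC=C)=C/C(=O)O | intermediate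
10 | (Z)-3-(2-hydroxy-4-methoxy-6-methylphenoxy)but-2-enoic acid | C/C(Oc1c(C)cc(OC)cc1O)=C/C(=O)O | intermediate
11 | 8-methoxy-4,6-dimethyl-2H-benzo[b][1,4]dioxepin-2-one | CC1=CC(=O)Oc2cc(OC)cc(C)c2O1 | intermediate
12 | methyl (E)-3-methoxybut-2-enoate | CO/C(C)=C/C(=O)OC | starting material
13 | (E)-3-methoxybut-2-enoic acid | CO/C(C)=C/C(=O)O | intermediate
14 | (E)-3-methoxybut-2-enoyl chloride | CO/C(C)=C/C(=O)Cl | intermediate
15 | 8-methoxy-4-[(3E)-4-methoxy-2-oxopent-3-en-1-yl]-6-methyl-2H-benzo[b][1,4]dioxepin-2-one (not isolated) | CO/C(C)=C/C(=O)CC1=CC(=O)Oc2cc(OC)cc(C)c2O1 | intermediate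
16 | 3-hydroxy-8-methoxy-1,6-dimethyl-11H-dibenzo[b,e][1,4]dioxepin-11-one | Cc1cc(O)cc2c1C(=O)Oc1cc(OC)cc(C)c1O2 | intermediate
17 | 2-bromo-3-hydroxy-8-methoxy-1,6-dimethyl-11H-dibenzo[b,e][1,4]dioxepin-11-one | Cc1c(Br)c(O)cc2c1C(=O)Oc1cc(OC)cc(C)c1O2 | intermediate
18 | 2-bromo-3,8-dihydroxy-1,6-dimethyl-11H-dibenzo[b,e][1,4]dioxepin-11-one | Cc1c(Br)c(O)cc2c1C(=O)Oc1cc(O)cc(C)c1O2 | intermediate
19 | 3-methylbut-2-enoic acid | CC(C)=CC(=O)O | starting material
20 | 2-bromo-3,8-dihydroxy-1,6-dimethyl-7-(3-methylbut-2-enoyl)-11H-dibenzo[b,e][1,4]dioxepin-11-one (not isolated) | Cc1c(Br)c(O)cc2c1C(=O)Oc1cc(O)c(C(=O)C=C(C)C)c(C)c1O2 | intermediate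
21 | 2-bromo-4-deformyl-mollicellin A (depsidone of 18 with a 2,2-dimethyl-2,3-dihydro-4H-pyran-4-one fused through its carbonyl carbon to C7 and its oxygen to C8) | Cc1c(Br)c(O)cc2c1C(=O)Oc1cc3c(c(C)c1O2)C(=O)CC(C)(C)O3 | intermediate
22 | 4-[chloro(methoxy)methyl] derivative of 21 (racemic at the new carbon, not isolated) | Cc1c(Br)c(O)c(C(Cl)OC)c2c1C(=O)Oc1cc3c(c(C)c1O2)C(=O)CC(C)(C)O3 | intermediate
23 | 2-bromo-mollicellin A (4-formyl derivative of 21) | Cc1c(Br)c(O)c(C=O)c2c1C(=O)Oc1cc3c(c(C)c1O2)C(=O)CC(C)(C)O3 | intermediate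
24 | Mollicellin A | Cc1cc(O)c(C=O)c2c1C(=O)Oc1cc3c(c(C)c1O2)C(=O)CC(C)(C)O3 | target

**Step count.** Total: 16 steps. Longest linear sequence: 13 steps (steps 1, 2, 3, 5, 6, 7, 8, 11, 12, 13, 14, 15, 16).

**Steps most likely to fail**

Step 11 (proposed new method). Acylation of the extended enolate at the α-carbon or on oxygen, base-induced opening of the aryl lactone, or stalling after acylation without ring closure would each stop the annulation. The fallback is the classical depsidone assembly by diaryl ether coupling and lactonisation, and it sets out from phenol 5. Methyl 2,4-dihydroxy-6-methylbenzoate is benzylated at the 4-hydroxyl (BnBr, K2CO3, acetone) to methyl 4-(benzyloxy)-2-hydroxy-6-methylbenzoate F1 and converted with Tf2O and pyridine into methyl 4-(benzyloxy)-6-methyl-2-(trifluoromethylsulfonyloxy)benzoate F2. Palladium-catalysed C–O coupling of F2 with 5 (Pd(OAc)2, 2-(di-tert-butylphosphino)-2',4',6'-triisopropylbiphenyl, K3PO4, toluene, 100 °C) should give methyl 2-[2-(allyloxy)-4-methoxy-6-methylphenoxy]-4-(benzyloxy)-6-methylbenzoate F3. Deallylation (Pd(PPh3)4, morpholine) then gives methyl 4-(benzyloxy)-2-(2-hydroxy-4-methoxy-6-methylphenoxy)-6-methylbenzoate F4. Cleavage of the hindered methyl ester (LiI, pyridine, reflux) gives 4-(benzyloxy)-2-(2-hydroxy-4-methoxy-6-methylphenoxy)-6-methylbenzoic acid F5. DCC closes the lactone to 3-(benzyloxy)-8-methoxy-1,6-dimethyl-11H-dibenzo[b,e][1,4]dioxepin-11-one F6, and hydrogenolysis (H2, Pd/C, EtOAc) comes back to the route at 16.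

Step 14. Acylation on ring A or at C9 of ring C, conjugate alkylation of the phenol leading to a dihydrocoumarin instead of acylation, ester formation at the ring A hydroxyl, and acid-induced breakdown of the depsidone are the ways this step may go wrong. The fallback builds ring D from an acetyl group and acetone and sets out from 18. Acetylation (Ac2O, pyridine) gives 2-bromo-1,6-dimethyl-11-oxo-11H-dibenzo[b,e][1,4]dioxepine-3,8-diyl diacetate F7. Fries rearrangement of the ring C acetate (TiCl4, 1,2-dichloroethane, 80 °C) gives 7-acetyl-2-bromo-8-hydroxy-1,6-dimethyl-11-oxo-11H-dibenzo[b,e][1,4]dioxepin-3-yl acetate F8. Kabbe condensation with acetone and pyrrolidine (MeOH, 40 °C) then forms the 2,2-dimethylchromanone by aldol condensation and oxa-Michael closure, removes the ring A acetate, and comes back to the route at 21.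

Step 8. Intermolecular ester formation, rearrangement of the activated acid to an N-acylurea, and conjugate addition of the phenol to the activated enoate may all outrun closure of the seven-membered ring. The fallback separates activation of the acid from unmasking of the phenol and sets out from acid 9. DCC and pentafluorophenol give pentafluorophenyl (Z)-3-[2-(allyloxy)-4-methoxy-6-methylphenoxy]but-2-enoate F9. Neutral deallylation (Pd(PPh3)4, PhSiH3, CH2Cl2) gives pentafluorophenyl (Z)-3-(2-hydroxy-4-methoxy-6-methylphenoxy)but-2-enoate F10. i-Pr2NEt at high dilution (CH2Cl2, 0.005 M) then closes the ring by intramolecular transesterification of the isolated active ester and comes back to the route at 11.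

**Further compounds**

F1 | step 11 | methyl 4-(benzyloxy)-2-hydroxy-6-methylbenzoate | COC(=O)c1c(C)cc(OCc2ccccc2)cc1O
F2 | step 11 | methyl 4-(benzyloxy)-6-methyl-2-(trifluoromethylsulfonyloxy)benzoate | COC(=O)c1c(C)cc(OCc2ccccc2)cc1OS(=O)(=O)C(F)(F)F
F3 | step 11 | methyl 2-[2-(allyloxy)-4-methoxy-6-methylphenoxy]-4-(benzyloxy)-6-methylbenzoate | COC(=O)c1c(C)cc(OCc2ccccc2)cc1Oc1c(C)cc(OC)cc1OCC=C
F4 | step 11 | methyl 4-(benzyloxy)-2-(2-hydroxy-4-methoxy-6-methylphenoxy)-6-methylbenzoate | COC(=O)c1c(C)cc(OCc2ccccc2)cc1Oc1c(C)cc(OC)cc1O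
F5 | step 11 | 4-(benzyloxy)-2-(2-hydroxy-4-methoxy-6-methylphenoxy)-6-methylbenzoic acid | OC(=O)c1c(C)cc(OCc2ccccc2)cc1Oc1c(C)cc(OC)cc1O
F6 | step 11 | 3-(benzyloxy)-8-methoxy-1,6-dimethyl-11H-dibenzo[b,e][1,4]dioxepin-11-one | Cc1cc(OCc3ccccc3)cc2c1C(=O)Oc1cc(OC)cc(C)c1O2
F7 | step 14 | 2-bromo-1,6-dimethyl-11-oxo-11H-dibenzo[b,e][1,4]dioxepine-3,8-diyl diacetate | Cc1c(Br)c(OC(C)=O)cc2c1C(=O)Oc1cc(OC(C)=O)cc(C)c1O2
F8 | step 14 | 7-acetyl-2-bromo-8-hydroxy-1,6-dimethyl-11-oxo-11H-dibenzo[b,e][1,4]dioxepin-3-yl acetate | Cc1c(Br)c(OC(C)=O)cc2c1C(=O)Oc1cc(O)c(C(C)=O)c(C)c1O2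
F9 | step 8 | pentafluorophenyl (Z)-3-[2-(allyloxy)-4-methoxy-6-methylphenoxy]but-2-enoate | C/C(Oc1c(C)cc(OC)cc1OCC=C)=C/C(=O)Oc1c(F)c(F)c(F)c(F)c1F
F10 | step 8 | pentafluorophenyl (Z)-3-(2-hydroxy-4-methoxy-6-methylphenoxy)but-2-enoate | C/C(Oc1c(C)cc(OC)cc1O)=C/C(=O)Oc1c(F)c(F)c(F)c(F)c1F
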